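The α-methylene-γ-butyrolactone (ring O–C16–C15–C1–C14) is opened at O–C14 and C15–C16, so that the carbonyl carbon and the ring oxygen arrive together as CO2. The precursor is the 14-membered carbocycle bearing a 1-iodovinyl group on C1 and a mesylate on C14 with inverted (R) configuration. Nickel-catalysed reductive carboxylation of the C15–I bond gives an acrylate carboxylate, which displaces the mesylate (5-exo-tet, inversion) to set the trans ring fusion. The step exploits the O=C–O unit flanked by vinylic C15 and carbinol carbon C14. The carbocycle is assembled from farnesol, acetylene and a vinylsilane by two Sharpless epoxidations and an alkenylzinc macrocyclisation.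

Key step: step 11

Remark (numbering): cembrane numbering is used for all macrocycles and, by extension, for the acyclic chain: C1 carries C15 (with methylene C17 and carbonyl C16), C3/C4 is the epoxide (C18 methyl on C4), C7=C8 and C11=C12 are the alkenes (C19, C20 methyls), C13 carries the acetate and C14 the lactone oxygen.

Step 1
Reactants: 1 (2E,6E)-farnesol
Product: 2 (2S,3S)-2,3-epoxyfarnesol
Conditions: Ti(OiPr)4 (5 mol%), L-(+)-DET (6 mol%), t-BuOOH, 4 Å MS, CH2Cl2, −20 °C
Reagents that add atoms: tert-butyl hydroperoxide, CC(C)(C)OO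
Why: Sharpless asymmetric epoxidation: the titanium–tartrate complex binds the primary allylic alcohol and with L-(+)-DET should deliver oxygen to the face that gives the (2S,3S)-epoxide (C3 and C4 of the target), leaving the two isolated trisubstituted alkenes untouched.

Step 2
Reactants: 2 (2S,3S)-2,3-epoxyfarnesol
Product: 4 (2S,3S)-2-[(3E)-4,8-dimethylnona-3,7-dien-1-yl]-2-methyl-3-(prop-2-yn-1-yl)oxirane, via epoxyfarnesyl triflate 3 (not isolated)
Conditions: Tf2O, 2,6-lutidine, CH2Cl2, −78 °C; then HC≡CLi (from acetylene, n-BuLi), THF/DMPU, −78 → −20 °C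
Reagents that add atoms: lithium acetylide, [Li]C#C
Why: SN2 alkylation of an acetylide: the primary triflate next to the epoxide is displaced at low temperature far faster than the hindered trisubstituted epoxide can be opened, which forms the C1–C2 bond and brings in C14 without touching C3 or C4.

Step 3
Reactants: 4 epoxy enyne
Product: 5 (2E,6E)-2,6-dimethyl-9-[(2S,3S)-2-methyl-3-(prop-2-yn-1-yl)oxiran-2-yl]nona-2,6-dien-1-ol
Conditions: SeO2 (0.3 equiv), t-BuOOH, CH2Cl2, 0 °C → rt
Reagents that add atoms: tert-butyl hydroperoxide, CC(C)(C)OO; selenium dioxide, O=[Se]=O (oxygen carrier)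
Why: SeO2 allylic (Riley) oxidation by ene reaction and [2,3]-sigmatropic shift, which in geranyl- and farnesyl-type chains is selective for the (E)-methyl group of the terminal isopropylidene unit and so should give the (E)-allylic alcohol at C13.

Step 4
Reactants: 5 allylic alcohol
Product: 6 (2E,6E)-2,6-dimethyl-9-[(2S,3S)-2-methyl-3-(prop-2-yn-1-yl)oxiran-2-yl]nona-2,6-dienal
Conditions: MnO2, CH2Cl2, rt
Reagents that add atoms: none
Why: MnO2 oxidises allylic alcohols selectively to enals without alkene isomerisation and leaves the epoxide and the terminal alkyne alone.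

Step 5
Reactants: 6 ynal
Product: 9 (1(14)E,3S,4S,7E,11E,13R)-3,4-epoxy-4,8,12-trimethylcyclotetradeca-1(14),7,11-trien-13-ol, via alkenyl(dicyclohexyl)borane 7 (not isolated), via alkenyl(ethyl)zinc 8 (not isolated)
Conditions: Cy2BH (from BH3·SMe2, cyclohexene), hexane, 0 °C; then slow addition to Et2Zn, (+)-DAIB [(2R)-3-exo-(dimethylamino)isoborneol, 5 mol%], hexane (2 mM), 0 °C; aq. NH4Cl
Reagents that add atoms: none
Why: Hydroboration of the terminal alkyne by the hindered dialkylborane (faster than reduction of the conjugated aldehyde) gives the (E)-alkenylborane, boron–zinc exchange gives the alkenylzinc, and its amino-alcohol-catalysed intramolecular addition to the aldehyde under high dilution (a macrocyclisation type known for 15- and 18-membered (E)-allylic alcohols) closes the 14-membered ring; (+)-DAIB, the antipode of the ligand that sends zinc-bound groups to the Si face, should direct C14 to the Re face of the enal and set C13 as R.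

Step 6
Reactants: 9 macrocyclic allylic alcohol
Product: 10 (1S,3S,4S,7E,11E,13S,14S)-1,14:3,4-diepoxy-4,8,12-trimethylcyclotetradeca-7,11-dien-13-ol
Conditions: Ti(OiPr)4 (1.0 equiv), L-(+)-DIPT (1.2 equiv), t-BuOOH, 4 Å MS, CH2Cl2, −20 °C
Reagents that add atoms: tert-butyl hydroperoxide, CC(C)(C)OO
Why: Reagent-controlled Sharpless epoxidation of a secondary allylic alcohol: with L-(+)-tartrate the (13R)-carbinol is the fast-reacting antipode for its (E)-C14=C1 alkene but the slow-reacting one for the C11=C12 alkene, so oxygen should be delivered to C14=C1 anti (erythro) to the hydroxyl, setting C14 (S) and C1 (S), while C13 keeps its geometry (descriptor S by priority change only).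

Step 7
Reactants: 10 epoxy alcohol
Product: 11 13-O-triethylsilyl ether of 10
Conditions: TESCl, imidazole, DMAP (cat.), CH2Cl2, 0 °C
Reagents that add atoms: chlorotriethylsilane, CC[Si](Cl)(CC)CC
Why: Standard silylation of the secondary alcohol; a silyl ether (not an acetate, which would migrate to the C14 alkoxide in step 8 and be ionised by nickel in step 11) masks O13 until the end.

Step 8
Reactants: 11 epoxy silyl ether
Product: 12 (1R,3S,4S,7E,11E,13S,14R)-3,4-epoxy-4,8,12-trimethyl-13-(triethylsilyloxy)-1-[1-(trimethylsilyl)ethenyl]cyclotetradeca-7,11-dien-14-ol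
Conditions: CH2=C(SiMe3)MgBr (from (1-bromovinyl)trimethylsilane, Mg), CuBr·SMe2 (15 mol%), THF, −30 → 0 °C; aq. NH4Cl
Reagents that add atoms: [1-(trimethylsilyl)ethenyl]magnesium bromide, C=C([Mg]Br)[Si](C)(C)C
Why: Copper-catalysed Grignard opening of an epoxide is an SN2 process with inversion; attack at C1, remote from the bulky and inductively deactivating silyloxy-bearing C13, should form C1–C15 anti to the C14 oxygen and set C1, while the hindered trisubstituted 3,4-epoxide is inert to cuprates.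

Step 9
Reactants: 12 vinylsilane alcohol
Product: 13 14-methanesulfonate of 12
Conditions: MsCl, Et3N, DMAP (cat.), CH2Cl2, 0 °C
Reagents that add atoms: methanesulfonyl chloride, CS(=O)(=O)Cl
Why: Sulfonylation of the C14 alcohol with retention turns the oxygen that served to build the stereotriad into the leaving group for the lactonisation.

Step 10
Reactants: 13 vinylsilane mesylate
Product: 14 (1R,3S,4S,7E,11E,13S,14R)-3,4-epoxy-1-(1-iodoethenyl)-4,8,12-trimethyl-13-(triethylsilyloxy)cyclotetradeca-7,11-dien-14-yl methanesulfonate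
Conditions: NIS, MeCN, 0 °C → rt, dark
Reagents that add atoms: N-iodosuccinimide, O=C1CCC(=O)N1I
Why: Ipso-iododesilylation of a 1,1-disubstituted vinylsilane: iodonium formation on the trisubstituted alkenes is reversible in the non-nucleophilic medium, whereas the silicon-stabilised intermediate collapses irreversibly to the 1-iodovinyl group by loss of the silyl group.

Step 11
Reactants: 14 iodovinyl mesylate
Product: 16 (1S,3S,4S,7E,11E,13S,14S)-3,4-epoxy-13-(triethylsilyloxy)cembra-7,11,15(17)-trien-16,14-olide, via cesium acrylate 15 (not isolated)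
Conditions: NiBr2(2,2'-bipyridine) (10 mol%), Mn powder, Et4NI (10 mol%), CO2 (1 atm), DMA, 25 °C; then Cs2CO3, 50 °C
Reagents that add atoms: carbon dioxide, O=C=O
Why: Zerovalent nickel inserts into the C15–I bond, the alkenylnickel species (after one-electron reduction by Mn) inserts CO2 to forge C15–C16, and the released acrylate carboxylate 15 attacks C14 from the side opposite the mesylate to forge O–C14. The closest known reactions are the nickel-catalysed reductive carboxylation of alkenyl halides and triflates with CO2 and Mn, and the cesium-carboxylate SN2 lactonisation of γ-sulfonyloxy acids. The lactone ring closes in the 5-exo-tet mode. The only stereocentre that reacts is C14, inverted from R to S (C1 changes descriptor from R to S by priority only), so the anti-13,14/anti-14,1 array built by the second Sharpless epoxidation and the anti epoxide opening becomes the syn-13,14, trans-fused array of the target. The step needs chemoselectivity for C(sp2)–I over the hindered secondary mesylate and the allylic silyl ether (oxidative addition to alkenyl iodides is far faster), and O-alkylation at C14 over E2 or attack on the trisubstituted 3,4-epoxide (the sulfonate in a 5-exo geometry is by far the best electrophile within reach). The acetate is introduced only afterwards because an allylic acetate would itself be ionised by zerovalent nickel.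

Step 12
Reactants: 16 silyl-protected lactone
Product: 17 (1S,3S,4S,7E,11E,13S,14S)-3,4-epoxy-13-hydroxycembra-7,11,15(17)-trien-16,14-olide
Conditions: TBAF, AcOH (1:1), THF, 0 °C
Reagents that add atoms: none
Why: Fluoride cleaves the Si–O bond; buffering with acetic acid keeps the medium from generating an alkoxide that could add to the α-methylene lactone or open it.

Step 13
Reactants: 17 hydroxy lactone
Product: 18 target
Conditions: Ac2O, pyridine, DMAP (cat.), CH2Cl2, 0 °C → rt
Reagents that add atoms: acetic anhydride, CC(=O)OC(C)=O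
Why: DMAP-catalysed acylation of the secondary allylic alcohol with retention gives the acetate.

Compound list
1 | (2E,6E)-farnesol, (2E,6E)-3,7,11-trimethyldodeca-2,6,10-trien-1-ol | OC/C=C(\C)CC/C=C(\C)CCC=C(C)C | starting material
2 | (2S,3S)-2,3-epoxyfarnesol, [(2S,3S)-3-[(3E)-4,8-dimethylnona-3,7-dien-1-yl]-3-methyloxiran-2-yl]methanol | OC[C@@H]1O[C@@]1(C)CC/C=C(\C)CCC=C(C)C | intermediate
3 | epoxyfarnesyl triflate, trifluoromethanesulfonate of 2 (not isolated) | O=S(=O)(OC[C@@H]1O[C@@]1(C)CC/C=C(\C)CCC=C(C)C)C(F)(F)F | intermediate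
4 | (2S,3S)-2-[(3E)-4,8-dimethylnona-3,7-dien-1-yl]-2-methyl-3-(prop-2-yn-1-yl)oxirane | C#CC[C@@H]1O[C@@]1(C)CC/C=C(\C)CCC=C(C)C | intermediate
5 | (2E,6E)-2,6-dimethyl-9-[(2S,3S)-2-methyl-3-(prop-2-yn-1-yl)oxiran-2-yl]nona-2,6-dien-1-ol | C#CC[C@@H]1O[C@@]1(C)CC/C=C(\C)CC/C=C(\C)CO | intermediate
6 | (2E,6E)-2,6-dimethyl-9-[(2S,3S)-2-methyl-3-(prop-2-yn-1-yl)oxiran-2-yl]nona-2,6-dienal | C#CC[C@@H]1O[C@@]1(C)CC/C=C(\C)CC/C=C(\C)C=O | intermediate
7 | dicyclohexyl[(1E)-3-{(2S,3S)-3-[(3E,7E)-4,8-dimethyl-9-oxonona-3,7-dien-1-yl]-3-methyloxiran-2-yl}prop-1-en-1-yl]borane (boron on C14; not isolated) | C1CCCCC1B(C2CCCCC2)/C=C/C[C@@H]3O[C@@]3(C)CC/C=C(\C)CC/C=C(\C)C=O | intermediate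
8 | ethyl[(1E)-3-{(2S,3S)-3-[(3E,7E)-4,8-dimethyl-9-oxonona-3,7-dien-1-yl]-3-methyloxiran-2-yl}prop-1-en-1-yl]zinc (zinc on C14; not isolated) | CC[Zn]/C=C/C[C@@H]1O[C@@]1(C)CC/C=C(\C)CC/C=C(\C)C=O | intermediate
9 | (1(14)E,3S,4S,7E,11E,13R)-3,4-epoxy-4,8,12-trimethylcyclotetradeca-1(14),7,11-trien-13-ol | O[C@@H]1/C=C/C[C@@H]2O[C@@]2(C)CC/C=C(\C)CC/C=C1\C | intermediate
10 | (1S,3S,4S,7E,11E,13S,14S)-1,14:3,4-diepoxy-4,8,12-trimethylcyclotetradeca-7,11-dien-13-ol | O[C@@H]1[C@@H]2O[C@H]2C[C@@H]3O[C@@]3(C)CC/C=C(\C)CC/C=C1\C | intermediate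
11 | 13-O-triethylsilyl ether of 10 | CC[Si](CC)(CC)O[C@@H]1[C@@H]2O[C@H]2C[C@@H]3O[C@@]3(C)CC/C=C(\C)CC/C=C1\C | intermediate
12 | (1R,3S,4S,7E,11E,13S,14R)-3,4-epoxy-4,8,12-trimethyl-13-(triethylsilyloxy)-1-[1-(trimethylsilyl)ethenyl]cyclotetradeca-7,11-dien-14-ol | C=C([Si](C)(C)C)[C@@H]1C[C@@H]2O[C@@]2(C)CC/C=C(\C)CC/C=C(\C)[C@H](O[Si](CC)(CC)CC)[C@@H]1O | intermediate
13 | 14-methanesulfonate of 12 (1R,3S,4S,13S,14R) | C=C([Si](C)(C)C)[C@@H]1C[C@@H]2O[C@@]2(C)CC/C=C(\C)CC/C=C(\C)[C@H](O[Si](CC)(CC)CC)[C@@H]1OS(C)(=O)=O | intermediate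
14 | (1R,3S,4S,7E,11E,13S,14R)-3,4-epoxy-1-(1-iodoethenyl)-4,8,12-trimethyl-13-(triethylsilyloxy)cyclotetradeca-7,11-dien-14-yl methanesulfonate | C=C(I)[C@@H]1C[C@@H]2O[C@@]2(C)CC/C=C(\C)CC/C=C(\C)[C@H](O[Si](CC)(CC)CC)[C@@H]1OS(C)(=O)=O | intermediate
15 | cesium 2-[(1S,3S,4S,7E,11E,13S,14R)-3,4-epoxy-14-(methylsulfonyloxy)-4,8,12-trimethyl-13-(triethylsilyloxy)cyclotetradeca-7,11-dien-1-yl]prop-2-enoate (not isolated) | [Cs+].[O-]C(=O)C(=C)[C@@H]1C[C@@H]2O[C@@]2(C)CC/C=C(\C)CC/C=C(\C)[C@H](O[Si](CC)(CC)CC)[C@@H]1OS(C)(=O)=O | intermediate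
16 | (1S,3S,4S,7E,11E,13S,14S)-3,4-epoxy-13-(triethylsilyloxy)cembra-7,11,15(17)-trien-16,14-olide | C=C1C(=O)O[C@H]2[C@H]1C[C@@H]1O[C@@]1(C)CC/C=C(\C)CC/C=C(\C)[C@@H]2O[Si](CC)(CC)CC | intermediate
17 | (1S,3S,4S,7E,11E,13S,14S)-3,4-epoxy-13-hydroxycembra-7,11,15(17)-trien-16,14-olide | C=C1C(=O)O[C@H]2[C@H]1C[C@@H]1O[C@@]1(C)CC/C=C(\C)CC/C=C(\C)[C@@H]2O | intermediate
18 | (1S,3S,4S,7E,11E,13S,14S)-13-acetoxy-3,4-epoxycembra-7,11,15(17)-trien-16,14-olide | C=C1C(=O)O[C@H]2[C@H]1C[C@@H]1O[C@@]1(C)CC/C=C(\C)CC/C=C(\C)[C@@H]2OC(C)=O | target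

Total step count: 13. Longest linear sequence: 13 steps, from farnesol 1.

Steps most likely to fail

Step 11 (key step). The alkenylnickel intermediate may be lost to reductive dimerisation or protodehalogenation before it captures CO2, or iodide may displace the mesylate before the carboxylate is formed, which would erode the configuration at C14. Fallback: setting out from 14, palladium-catalysed hydroxycarbonylation (PdCl2(PPh3)2, CO 1 atm, H2O, Et3N, DMF, 50 °C) should give the acrylic acid 2-[(1S,3S,4S,7E,11E,13S,14R)-3,4-epoxy-14-(methylsulfonyloxy)-4,8,12-trimethyl-13-(triethylsilyloxy)cyclotetradeca-7,11-dien-1-yl]prop-2-enoic acid F1, and Cs2CO3 in DMF at 50 °C should then close the lactone by the same 5-exo-tet inversion, coming back to the route at 16.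

Step 5 (macrocyclisation). Intermolecular oligomerisation, ethyl transfer from Et2Zn to the enal, reduction of the enal by the borane, or poor facial control (if the remote epoxide is mismatched with the ligand) may compete with ring closure. Fallback: setting out from 6, NIS and AgNO3 (cat.) in acetone should give the iodoalkyne (2E,6E)-9-[(2S,3S)-3-(3-iodoprop-2-yn-1-yl)-2-methyloxiran-2-yl]-2,6-dimethylnona-2,6-dienal F2. A Nozaki–Hiyama–Kishi macrocyclisation (CrCl2, NiCl2 cat., THF, high dilution) should give the cyclic propargylic alcohol (3S,4S,7E,11E)-3,4-epoxy-4,8,12-trimethylcyclotetradeca-7,11-dien-1(14)-yn-13-ol F3 as both C13 epimers. MnO2 should oxidise it to the ynone (3S,4S,7E,11E)-3,4-epoxy-4,8,12-trimethylcyclotetradeca-7,11-dien-1(14)-yn-13-one F4. Asymmetric transfer hydrogenation (RuCl(p-cymene)[(S,S)-TsDPEN], i-PrOH) should give the single propargylic alcohol (3S,4S,7E,11E,13S)-3,4-epoxy-4,8,12-trimethylcyclotetradeca-7,11-dien-1(14)-yn-13-ol F5, and trans-selective reduction with Red-Al (THF, 0 °C) comes back to the route at 9.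

Step 8 (epoxide opening). The hindered internal epoxide inside the macrocycle may open too slowly or without regiocontrol, and the triethylsilyl group may migrate to the new alkoxide. Fallback: setting out from 11, lithium (trimethylsilyl)acetylide pre-complexed with BF3·OEt2 (THF, −78 °C) should open the epoxide at C1 with inversion to give (1S,3S,4S,7E,11E,13S,14R)-3,4-epoxy-4,8,12-trimethyl-13-(triethylsilyloxy)-1-[(trimethylsilyl)ethynyl]cyclotetradeca-7,11-dien-14-ol F6. K2CO3 in MeOH should give the terminal alkyne (1S,3S,4S,7E,11E,13S,14R)-3,4-epoxy-1-ethynyl-4,8,12-trimethyl-13-(triethylsilyloxy)cyclotetradeca-7,11-dien-14-ol F7. Stannylcupration with Me3SnCu·SMe2 and MeOH (THF, −63 °C) should give the internal alkenylstannane (1R,3S,4S,7E,11E,13S,14R)-3,4-epoxy-4,8,12-trimethyl-13-(triethylsilyloxy)-1-[1-(trimethylstannyl)ethenyl]cyclotetradeca-7,11-dien-14-ol F8. Iodine (CH2Cl2, 0 °C) should give (1R,3S,4S,7E,11E,13S,14R)-3,4-epoxy-1-(1-iodoethenyl)-4,8,12-trimethyl-13-(triethylsilyloxy)cyclotetradeca-7,11-dien-14-ol F9, and mesylation (MsCl, Et3N) comes back to the route at 14; this detour also bypasses the iododesilylation of step 10.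

Further compounds
F1 | step 11 | 2-[(1S,3S,4S,7E,11E,13S,14R)-3,4-epoxy-14-(methylsulfonyloxy)-4,8,12-trimethyl-13-(triethylsilyloxy)cyclotetradeca-7,11-dien-1-yl]prop-2-enoic acid | OC(=O)C(=C)[C@@H]1C[C@@H]2O[C@@]2(C)CC/C=C(\C)CC/C=C(\C)[C@H](O[Si](CC)(CC)CC)[C@@H]1OS(C)(=O)=O
F2 | step 5 | (2E,6E)-9-[(2S,3S)-3-(3-iodoprop-2-yn-1-yl)-2-methyloxiran-2-yl]-2,6-dimethylnona-2,6-dienal | IC#CC[C@@H]1O[C@@]1(C)CC/C=C(\C)CC/C=C(\C)C=O
F3 | step 5 | (3S,4S,7E,11E)-3,4-epoxy-4,8,12-trimethylcyclotetradeca-7,11-dien-1(14)-yn-13-ol, both C13 epimers | OC1C#CC[C@@H]2O[C@@]2(C)CC/C=C(\C)CC/C=C1\C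
F4 | step 5 | (3S,4S,7E,11E)-3,4-epoxy-4,8,12-trimethylcyclotetradeca-7,11-dien-1(14)-yn-13-one | O=C1C#CC[C@@H]2O[C@@]2(C)CC/C=C(\C)CC/C=C1\C
F5 | step 5 | (3S,4S,7E,11E,13S)-3,4-epoxy-4,8,12-trimethylcyclotetradeca-7,11-dien-1(14)-yn-13-ol | O[C@@H]1C#CC[C@@H]2O[C@@]2(C)CC/C=C(\C)CC/C=C1\C
F6 | step 8 | (1S,3S,4S,7E,11E,13S,14R)-3,4-epoxy-4,8,12-trimethyl-13-(triethylsilyloxy)-1-[(trimethylsilyl)ethynyl]cyclotetradeca-7,11-dien-14-ol | C[Si](C)(C)C#C[C@@H]1C[C@@H]2O[C@@]2(C)CC/C=C(\C)CC/C=C(\C)[C@H](O[Si](CC)(CC)CC)[C@@H]1O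
F7 | step 8 | (1S,3S,4S,7E,11E,13S,14R)-3,4-epoxy-1-ethynyl-4,8,12-trimethyl-13-(triethylsilyloxy)cyclotetradeca-7,11-dien-14-ol | C#C[C@@H]1C[C@@H]2O[C@@]2(C)CC/C=C(\C)CC/C=C(\C)[C@H](O[Si](CC)(CC)CC)[C@@H]1O
F8 | step 8 | (1R,3S,4S,7E,11E,13S,14R)-3,4-epoxy-4,8,12-trimethyl-13-(triethylsilyloxy)-1-[1-(trimethylstannyl)ethenyl]cyclotetradeca-7,11-dien-14-ol | C=C([Sn](C)(C)C)[C@@H]1C[C@@H]2O[C@@]2(C)CC/C=C(\C)CC/C=C(\C)[C@H](O[Si](CC)(CC)CC)[C@@H]1O
F9 | step 8 | (1R,3S,4S,7E,11E,13S,14R)-3,4-epoxy-1-(1-iodoethenyl)-4,8,12-trimethyl-13-(triethylsilyloxy)cyclotetradeca-7,11-dien-14-ol | C=C(I)[C@@H]1C[C@@H]2O[C@@]2(C)CC/C=C(\C)CC/C=C(\C)[C@H](O[Si](CC)(CC)CC)[C@@H]1O
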